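# Proposed synthesis of CNP0311864.1 (27) through a gold-catalysed furan–ynol ether cyclisation

## Analysis of the target

The target 27 is a 2H-chromene: benzene ring A (C4a–C8a) fused to pyran ring B (O1, C2, C3=C4). Ring A is contiguously tetrasubstituted. C8a carries O1, C8 a free hydroxyl, C5 the 3-(2,4-dihydroxyphenyl)-3-oxopropyl arm (a dihydrochalcone ending in resorcinol ring C), and C4a the C4 end of the pyran; C6 and C7 are unsubstituted.

The only stereocentre is C2 (R), a fully substituted carbon bound to O1, a methyl group, C3 and the (E)-4-hydroxy-4-methylpent-2-enyl chain. Nothing in the molecule can relay it, so it has to be set absolutely. It is also the sp3 carbon of a 2H-chromene, so it can be lost by electrocyclic opening to the o-quinone methide under UV light or strong heating.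

The sensitive groups are the tertiary allylic alcohol (ionises with acid), the styrene-like C3=C4 bond, three electron-rich phenols, and three C=C bonds that rule out hydrogenation and hydrogenolysis. The difficulties are therefore the oxygenated quaternary centre, the substitution pattern of ring A with the correct oxygen at C8, and a protecting-group plan that ends without acid.

The strategy rests on the C8–OH/C8a–O1 pair together with the bridge C2–C3–C4 that links the O1-bearing carbon to C4a. A furan joined at its C2 through two CH2 groups and the carbinol carbon to an ethynyl ether maps onto this atom for atom: furan C2–C5 become C4a, C5, C6 and C7, the two alkyne carbons become C8a and C8, and the furan oxygen becomes the C8 hydroxyl.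

## Retrosynthetic reasoning

**27 from 26.** The last operation only cleaves three aryl O–Si bonds. Silyl ethers are chosen for all three phenols so that the final reagent is buffered fluoride at 0 °C; an acid-labile phenol protecting group would put the tertiary allylic alcohol and the chromene at risk in the last step.

**26 from 22 and 25.** The arm is cut at the C5–CH2 bond, giving aryl iodide 22 and the three-carbon aryl vinyl carbinol 25. The forward reaction is a Heck arylation that ends by β-hydride elimination toward the carbinol, so the saturated ketone forms directly. A cut between the two CH2 groups (aldol logic) would give a chalcone, which would need a selective 1,4-reduction beside two other alkenes and a base-stable protecting-group set. 25 comes from aldehyde 23 through silyl ether 24 and a vinyl addition.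

**22 from 19 and 20.** The side chain is cut at the C–CH3 bond of the carbinol (methyl nucleophile on enone 21) and at the C2'=C3' double bond (stabilised ylide 20 on aldehyde 19), which fixes the E geometry. 19 is the oxidation product of alcohol 18, freed from the bis-silyl ether 17. The side chain is finished before the arm because the aryl ketone of 26 would not survive the methyl addition.

**17 from 15.** The C3=C4 double bond is taken out, leaving chroman 15. The forward step is a benzylic bromination at C4, the only benzylic sp3 position, followed by loss of HBr through intermediate 16. The double bond is introduced after ring construction because the ring-forming step needs a saturated, alkene-free tether.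

**15 from 13.** The iodine at C5 and the silyl group on the C8 oxygen are removed in turn (15 from 14, 14 from 13). The free C8 hydroxyl of 13 directs an electrophile to its para position, which is C5, so the handle for the arm is placed before the phenol is capped.

**13 from 10 (the central disconnection).** Ring A is opened back to a furan and ring B is opened at C4a–C8a. This cuts C4a–C8a, C7–C8 and the C8–OH bond and leads to ethynyl ether 10. It is made here because the C8–OH/C8a–O1 pattern is exactly what the furan–yne isomerisation delivers, and because none of the bonds at the stereocentre is involved. The forward reaction has to form both rings in one operation and place the hydroxyl on C8.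

**10 from 7 and 8.** The O–C(sp) bond is cut, giving tertiary alcohol 7 and trichloroethylene 8. The carbinol oxygen becomes O1 and the C–O bond at the stereocentre is never broken. The primary oxygen carries a triisopropylsilyl rather than a tert-butyldimethylsilyl group: the potassium alkoxide of the tertiary alcohol sits in a 1,3-relationship to the primary silyl ether, and a small silyl group could migrate from oxygen to oxygen, after which the wrong alkoxide would be vinylated.

**7 from 4.** The tertiary carbinol of 7 comes from diol 6, this from epoxy alcohol 5 by hydride delivery to C2, and 5 from the E allylic alcohol 4 by a tartrate-controlled epoxidation. That step sets the only stereocentre of the synthesis; the C3–O bond made there is the one that ends as C2–O1.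

**4 from 1 and 2.** The C2=C3 bond of ester 3 is cut to ketone 1 and phosphonate 2; reduction of 3 gives 4. The E geometry matters because the Z isomer would give the enantiomeric carbinol in the epoxidation.

## Alternatives that were turned down

**Alternative 1: intramolecular aryl etherification.**
- Disconnection: O1–C8a. The precursor is the aryl bromide 3-bromo-2-[(1Z,3R)-3-hydroxy-3-methylhexa-1,5-dien-1-yl]-4-(methoxymethoxy)benzaldehyde A1.
- Forward step: Pd(OAc)2 with a bulky di-tert-butyl(biaryl)phosphine and Cs2CO3, or CuI with 1,10-phenanthroline, couples the tertiary alkoxide with the bromide to give (2R)-2-allyl-8-(methoxymethoxy)-2-methyl-2H-chromene-5-carbaldehyde A2.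
- For it: ring A is bought with its carbon at C5 and oxygen at C8 in place; the C3=C4 bond is already present as the Z-alkene; the allyl group is a short handle for the side chain. On convergence and on steps after ring closure it is stronger than the chosen plan.
- Against it: the bromide of A1 sits between the methoxymethoxy group and the alkenyl group, so oxidative addition and C–O reductive elimination are both hindered. The aryl–palladium intermediate has a competing 7-exo Heck closure onto the allyl group. The Z-styrenyl tertiary allylic alcohol ionises and dehydrates easily and must keep its geometry. The stereocentre would come from an asymmetric addition to a methyl ketone, where selectivity is less dependable than an epoxidation of a trisubstituted allylic alcohol.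
- Comparison: the chosen strategy is longer after the ring-forming step, but offers a cyclisation at or below room temperature with no hindered cross-coupling and no Heck competition, and a stereocentre made by a well-tested reaction.

**Alternative 2: gold-catalysed hydroarylation of an aryl propargyl ether.**
- Disconnection: C4–C4a. The precursor is the citramalate-derived ether tert-butyl{[(3R)-3-[5-bromo-2-(methoxymethoxy)phenoxy]-3-methylpent-4-yn-1-yl]oxy}dimethylsilane A3.
- Forward step: Ph3PAuNTf2 activates the terminal alkyne and the arene carbon ortho to oxygen attacks it (6-endo), giving tert-butyl{2-[(2R)-5-bromo-8-(methoxymethoxy)-2-methyl-2H-chromen-2-yl]ethoxy}dimethylsilane A4.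
- For it: A4 has the C3=C4 bond, the C5 halogen and the protected C8 oxygen at once. It corresponds to 17 of the chosen route, which needs three further steps after its ring closure to get there. On step economy after cyclisation this alternative is clearly stronger, and cyclisation of aryl propargyl ethers to 2H-chromenes is robust.
- Against it: the weak point is before the key step. The O1–C2 bond of A3 must be formed between a phenol and a tertiary propargylic centre. The usual copper-catalysed propargylic etherification passes through an ionised propargyl/allenylidene species and would erase the stereocentre, and direct arylation of a tertiary propargylic alkoxide with an unactivated arene is poor. The ring must also close at the carbon next to bromine, the more crowded ortho position.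
- Comparison: the chosen strategy gives up the direct access to the chromene but never makes or breaks a bond at the stereocentre after the epoxidation, because the oxygen of the carbinol itself becomes O1.

**Alternative 3: one-carbon ring expansion of a benzofuran-3-one.**
- Disconnection: C3–C4 and C4–C4a. The precursor is (2R)-4-bromo-7-(methoxymethoxy)-2-methyl-2-(prop-2-en-1-yl)-1-benzofuran-3(2H)-one A5.
- Forward step: Me3SiCHN2 with BF3·OEt2 or Sc(OTf)3 adds to the ketone, and an aryl shift with loss of N2 gives (2R)-5-bromo-8-(methoxymethoxy)-2-methyl-2-(prop-2-en-1-yl)-2H-chromen-3(4H)-one A6.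
- For it: the quaternary centre of A5 can be set by a catalytic asymmetric allylation of the benzofuranone, which is as good as or better than the epoxidation route in catalyst economy, and ring A again comes with its substituents.
- Against it: the ketone of A5 is deactivated (it is conjugated to the ring oxygen through the arene) and crowded by the peri bromine and the quaternary C2. Migration of the aryl group has to beat migration of the oxygen-bearing quaternary carbon. Epoxide formation and double insertion are known side paths of this homologation. A6 is an easily enolised, air-sensitive chroman-3-one that still needs reduction and regioselective dehydration to give C3=C4.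
- Comparison: step counts are similar. The chosen strategy offers a ring construction whose connectivity is fixed by the tether, with no question of migratory aptitude.

Key step: step 7

## Remarks before the steps

- The primary alcohol is carried as a triisopropylsilyl ether (not tert-butyldimethylsilyl) so that no silyl shift to the neighbouring tertiary potassium alkoxide can occur in step 6.
- Intermediates are numbered when they build up in the flask before the next reagent is added, and also the two metal-free valence tautomers of the key step. Alkoxides, acetylides and metal-bound species are treated in the Why lines.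
- From 17 onward all compounds are kept at or below 60 °C and away from UV light, because a 2H-chromene can racemise at C2 through electrocyclic ring opening.
- The descriptor at the stereocentre changes from S (5–15) to R (16–27) only because the CIP ranking of C3 changes; no bond to that carbon is touched after step 3.

## Steps

Step 1
Reactants: 1 4-(furan-2-yl)butan-2-one; 2 triethyl phosphonoacetate
Product: 3 ethyl (2E)-5-(furan-2-yl)-3-methylpent-2-enoate
Conditions: NaH, THF, 0 °C → rt; E isomer separated by chromatography
Reagents that add atoms: none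
Why: Horner–Wadsworth–Emmons olefination of a methyl ketone should favour the E ester (ester trans to the larger chain); the minor Z ester is removed because geometric purity limits the enantiomeric purity reached in step 3.

Step 2
Reactants: 3 ethyl (2E)-5-(furan-2-yl)-3-methylpent-2-enoate
Product: 4 (2E)-5-(furan-2-yl)-3-methylpent-2-en-1-ol
Conditions: i-Bu2AlH (2.2 equiv), CH2Cl2, −78 °C; Rochelle salt work-up
Reagents that add atoms: none
Why: 1,2-Reduction of an α,β-unsaturated ester by an aluminium hydride gives the allylic alcohol without touching the alkene geometry or the furan.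

Step 3
Reactants: 4 (2E)-5-(furan-2-yl)-3-methylpent-2-en-1-ol
Product: 5 {(2S,3S)-3-[2-(furan-2-yl)ethyl]-3-methyloxiran-2-yl}methanol
Conditions: Ti(OiPr)4 (10 mol %), L-(+)-diethyl tartrate (12 mol %), t-BuOOH, 4 Å molecular sieves, CH2Cl2, −20 °C
Reagents that add atoms: tert-butyl hydroperoxide, CC(C)(C)OO
Why: Sharpless asymmetric epoxidation; with L-(+)-tartrate an E-3,3-disubstituted allylic alcohol of the geraniol type is epoxidised on the face that gives the (2S,3S)-epoxide, which sets the configuration of the later C2. The furan has no directing hydroxyl next to it and should not be oxidised at −20 °C.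

Step 4
Reactants: 5 {(2S,3S)-3-[2-(furan-2-yl)ethyl]-3-methyloxiran-2-yl}methanol
Product: 6 (3S)-5-(furan-2-yl)-3-methylpentane-1,3-diol
Conditions: NaAlH2(OCH2CH2OMe)2, THF, 0 °C
Reagents that add atoms: none
Why: Hydride is delivered within the alkoxy-aluminate to C2 of the 2,3-epoxy alcohol, giving the 1,3-diol; the C3–O bond is not touched, so the tertiary carbinol keeps its configuration.

Step 5
Reactants: 6 (3S)-5-(furan-2-yl)-3-methylpentane-1,3-diol
Product: 7 (3S)-5-(furan-2-yl)-3-methyl-1-{[tri(propan-2-yl)silyl]oxy}pentan-3-ol
Conditions: i-Pr3SiCl, imidazole, DMF, 0 °C → rt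
Reagents that add atoms: chlorotri(propan-2-yl)silane, CC(C)[Si](Cl)(C(C)C)C(C)C
Why: Silylation is selective for the primary hydroxyl over the tertiary one; the bulky silyl group is chosen because it does not migrate to a neighbouring alkoxide.

Step 6
Reactants: 7 (3S)-5-(furan-2-yl)-3-methyl-1-{[tri(propan-2-yl)silyl]oxy}pentan-3-ol; 8 trichloroethylene
Product: 10 {[(3S)-3-(ethynyloxy)-5-(furan-2-yl)-3-methylpentyl]oxy}tri(propan-2-yl)silane, via dichlorovinyl ether 9 (not isolated)
Conditions: KH, THF, 0 °C → rt; 8, −50 °C → rt; then n-BuLi (2.5 equiv), −78 → −40 °C; MeOH, −78 °C; cold work-up, used at once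
Reagents that add atoms: none
Why: Greene ynol ether synthesis: the potassium alkoxide adds to dichloroacetylene formed in situ from 8 to give the (E)-1,2-dichlorovinyl ether 9; n-BuLi then eliminates HCl and exchanges the remaining chlorine, and protonation of the lithium acetylide gives the ethynyl ether. Tertiary alkoxides are known substrates, any furan lithiation is reversed by the protic quench, and the product is kept cold because tertiary ethynyl ethers lose ketene by a retro-ene path on warming.

Step 7
Reactants: 10 {[(3S)-3-(ethynyloxy)-5-(furan-2-yl)-3-methylpentyl]oxy}tri(propan-2-yl)silane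
Product: 13 (2S)-2-methyl-2-(2-{[tri(propan-2-yl)silyl]oxy}ethyl)-3,4-dihydro-2H-chromen-8-ol, via oxepine 11 (not isolated), via arene oxide 12 (not isolated)
Conditions: Ph3PAuNTf2 (5 mol %), dry CH2Cl2 (0.02 M), slow addition of 10, 0 °C → rt
Reagents that add atoms: none
Why: Cationic monovalent gold from Ph3PAuNTf2 coordinates the ethynyl ether, whose oxygen makes the O-bearing alkyne carbon the electrophilic one (ketene-oxonium character); furan C2 attacks it in a 6-exo-dig closure that forms C4a–C8a and ring B and leaves a cyclopropyl gold carbene at the former terminal carbon. Opening of the furan C–O bond gives a (Z)-dienal gold carbene, the aldehyde oxygen adds to the carbene carbon and releases the catalyst as oxepine 11, and a 6π electrocyclisation closes the C7–C8 bond to arene oxide 12, which is how ring A is closed. Heterolysis of the C7–O bond of 12 is favoured because the resulting cation is stabilised at C8a by O1, so the oxygen stays on C8 and proton loss gives the C8 phenol and not its C7 isomer. The closest known reaction type is the gold-catalysed furan–yne phenol synthesis in its variant with furans tethered to alkynyl ethers and ynamides, which gives 8-hydroxychromans and 7-hydroxyindolines; the present substrate differs only in the tertiary centre next to oxygen. No stereocentre is formed, and none of the four bonds at the carbinol carbon takes part, so its configuration is carried over unchanged. The step needs attack at the internal alkyne carbon (secured by the ynol ether polarisation), attack by furan C2 within the molecule rather than by C5 of a second molecule or by the product phenol (secured by the six-membered transition state, slow addition and dilution), and survival of the tertiary C–O bond (secured by working at 0 °C with a non-acidic counter-ion and dry solvent).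

Step 8
Reactants: 13 (2S)-2-methyl-2-(2-{[tri(propan-2-yl)silyl]oxy}ethyl)-3,4-dihydro-2H-chromen-8-ol
Product: 14 (2S)-5-iodo-2-methyl-2-(2-{[tri(propan-2-yl)silyl]oxy}ethyl)-3,4-dihydro-2H-chromen-8-ol
Conditions: N-iodosuccinimide (1.05 equiv), CF3CO2H (10 mol %), MeCN, −20 → 0 °C
Reagents that add atoms: N-iodosuccinimide, O=C1CCC(=O)N1I
Why: Electrophilic aromatic iodination of a free phenol goes para to the hydroxyl, which is C5; the ether oxygen O1 directs to C6 less strongly, so the halogenation is done before the phenol is capped.

Step 9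
Reactants: 14 (2S)-5-iodo-2-methyl-2-(2-{[tri(propan-2-yl)silyl]oxy}ethyl)-3,4-dihydro-2H-chromen-8-ol
Product: 15 {[(2S)-5-iodo-2-methyl-2-(2-{[tri(propan-2-yl)silyl]oxy}ethyl)-3,4-dihydro-2H-chromen-8-yl]oxy}tri(propan-2-yl)silane
Conditions: i-Pr3SiCl, imidazole, DMF, rt
Reagents that add atoms: chlorotri(propan-2-yl)silane, CC(C)[Si](Cl)(C(C)C)C(C)C
Why: Standard silylation of a phenol; the aryl silyl ether is inert to bromine radicals, base, oxidants and organomagnesium reagents and is cleaved by fluoride at the end.

Step 10
Reactants: 15 {[(2S)-5-iodo-2-methyl-2-(2-{[tri(propan-2-yl)silyl]oxy}ethyl)-3,4-dihydro-2H-chromen-8-yl]oxy}tri(propan-2-yl)silane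
Product: 17 {[(2R)-5-iodo-2-methyl-2-(2-{[tri(propan-2-yl)silyl]oxy}ethyl)-2H-chromen-8-yl]oxy}tri(propan-2-yl)silane, via 4-bromochroman 16 (not isolated)
Conditions: N-bromosuccinimide (1.05 equiv), AIBN (5 mol %), PhCF3, 80 °C; then DBU, 0 °C → rt, dark
Reagents that add atoms: N-bromosuccinimide, O=C1CCC(=O)N1Br (its bromine is present in intermediate 16 only)
Why: Wohl–Ziegler bromination at C4, the only benzylic sp3 position and one activated by O1 through the ring, followed by E2 loss of HBr toward C3; this is the known route from 2,2-disubstituted chromans to 2H-chromenes. C2 is not involved.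

Step 11
Reactants: 17 {[(2R)-5-iodo-2-methyl-2-(2-{[tri(propan-2-yl)silyl]oxy}ethyl)-2H-chromen-8-yl]oxy}tri(propan-2-yl)silane
Product: 18 2-[(2R)-5-iodo-2-methyl-8-{[tri(propan-2-yl)silyl]oxy}-2H-chromen-2-yl]ethan-1-ol
Conditions: HCl (1 % in MeOH), THF, 0 °C → rt
Reagents that add atoms: none
Why: Acid-catalysed methanolysis cleaves an alkyl silyl ether much faster than an aryl silyl ether, because the aryl ether oxygen is far less basic; this is the reverse of the order under fluoride and is the known way to free an alcohol beside a silylated phenol.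

Step 12
Reactants: 18 2-[(2R)-5-iodo-2-methyl-8-{[tri(propan-2-yl)silyl]oxy}-2H-chromen-2-yl]ethan-1-ol
Product: 19 [(2R)-5-iodo-2-methyl-8-{[tri(propan-2-yl)silyl]oxy}-2H-chromen-2-yl]acetaldehyde
Conditions: Dess–Martin periodinane, NaHCO3, CH2Cl2, 0 °C → rt
Reagents that add atoms: none
Why: Dess–Martin oxidation under buffered, non-basic conditions; this matters because the β-aryloxy aldehyde would open ring B by E1cB elimination if it met base. Chroman-2-ylacetaldehydes of this kind are known and isolable.

Step 13
Reactants: 19 [(2R)-5-iodo-2-methyl-8-{[tri(propan-2-yl)silyl]oxy}-2H-chromen-2-yl]acetaldehyde; 20 1-(triphenyl-λ5-phosphanylidene)propan-2-one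
Product: 21 (3E)-5-[(2R)-5-iodo-2-methyl-8-{[tri(propan-2-yl)silyl]oxy}-2H-chromen-2-yl]pent-3-en-2-one
Conditions: toluene, 60 °C, dark
Reagents that add atoms: none
Why: Wittig reaction of a stabilised keto-ylide with an aliphatic aldehyde gives the E enone under neutral conditions, which spares the base-sensitive aldehyde.

Step 14
Reactants: 21 (3E)-5-[(2R)-5-iodo-2-methyl-8-{[tri(propan-2-yl)silyl]oxy}-2H-chromen-2-yl]pent-3-en-2-one
Product: 22 (3E)-5-[(2R)-5-iodo-2-methyl-8-{[tri(propan-2-yl)silyl]oxy}-2H-chromen-2-yl]-2-methylpent-3-en-2-ol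
Conditions: MeMgBr (1.5 equiv), CeCl3, THF, −78 °C; aq. NH4Cl
Reagents that add atoms: methylmagnesium bromide, C[Mg]Br
Why: 1,2-Addition of a methyl organometallic to a methyl enone; the cerium additive favours carbonyl addition over conjugate addition and over γ-deprotonation, which could expel the aryloxide. The aryl iodide does not exchange with a methylmagnesium reagent at −78 °C.

Step 15
Reactants: 23 2,4-dihydroxybenzaldehyde
Product: 24 2,4-bis{[tri(propan-2-yl)silyl]oxy}benzaldehyde
Conditions: i-Pr3SiCl (2.4 equiv), imidazole, DMAP (cat.), DMF, rt → 40 °C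
Reagents that add atoms: chlorotri(propan-2-yl)silane, CC(C)[Si](Cl)(C(C)C)C(C)C
Why: Silylation of both phenols; the hydrogen-bonded ortho hydroxyl reacts more slowly, hence the excess and the acyl-transfer catalyst.

Step 16
Reactants: 24 2,4-bis{[tri(propan-2-yl)silyl]oxy}benzaldehyde
Product: 25 1-(2,4-bis{[tri(propan-2-yl)silyl]oxy}phenyl)prop-2-en-1-ol (racemic)
Conditions: CH2=CHMgBr, THF, −78 °C; quench at −78 °C
Reagents that add atoms: vinylmagnesium bromide, C=C[Mg]Br
Why: Grignard addition to an aryl aldehyde; the cold quench and the bulky silyl group prevent transfer of the ortho silyl group to the new magnesium alkoxide. The new stereocentre is left racemic because it becomes the ketone carbon in step 17.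

Step 17
Reactants: 22 (3E)-5-[(2R)-5-iodo-2-methyl-8-{[tri(propan-2-yl)silyl]oxy}-2H-chromen-2-yl]-2-methylpent-3-en-2-ol; 25 1-(2,4-bis{[tri(propan-2-yl)silyl]oxy}phenyl)prop-2-en-1-ol
Product: 26 1-(2,4-bis{[tri(propan-2-yl)silyl]oxy}phenyl)-3-[(2R)-2-[(2E)-4-hydroxy-4-methylpent-2-en-1-yl]-2-methyl-8-{[tri(propan-2-yl)silyl]oxy}-2H-chromen-5-yl]propan-1-one
Conditions: Pd(OAc)2 (5 mol %), n-Bu4NCl, NaHCO3, DMF, 45 °C, dark; 25 in excess
Reagents that add atoms: none
Why: Heck arylation of a secondary allylic alcohol under ligand-free phase-transfer (Jeffery) conditions: the aryl–palladium species (divalent palladium, from oxidative addition of the iodide to zerovalent palladium) adds across the terminal alkene with the aryl group on the CH2 end, and β-hydride elimination toward the carbinol carbon gives the enol and hence the saturated ketone. The C5–CH2 bond and the ketone are made in one step, with no enone to reduce beside the C3=C4 and side-chain alkenes; the internal, trisubstituted-carbinol alkene of 22 and the ring alkene are much less reactive than the monosubstituted alkene of 25.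

Step 18
Reactants: 26 1-(2,4-bis{[tri(propan-2-yl)silyl]oxy}phenyl)-3-[(2R)-2-[(2E)-4-hydroxy-4-methylpent-2-en-1-yl]-2-methyl-8-{[tri(propan-2-yl)silyl]oxy}-2H-chromen-5-yl]propan-1-one
Product: 27 1-(2,4-dihydroxyphenyl)-3-{(2R)-8-hydroxy-2-[(2E)-4-hydroxy-4-methylpent-2-en-1-yl]-2-methyl-2H-chromen-5-yl}propan-1-one (CNP0311864.1)
Conditions: n-Bu4NF (3.3 equiv), AcOH (3.3 equiv), THF, 0 °C, degassed, dark
Reagents that add atoms: none
Why: Fluoride cleaves aryl silyl ethers rapidly at 0 °C; the acetic acid buffer keeps the electron-rich phenoxides from air oxidation, and neither the tertiary allylic alcohol nor the chromene is affected.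

## Compound list

1 | 4-(furan-2-yl)butan-2-one | CC(=O)CCc1ccco1 | starting material
2 | triethyl phosphonoacetate | CCOC(=O)CP(=O)(OCC)OCC | starting material
3 | ethyl (2E)-5-(furan-2-yl)-3-methylpent-2-enoate | CCOC(=O)/C=C(\C)CCc1ccco1 | intermediate
4 | (2E)-5-(furan-2-yl)-3-methylpent-2-en-1-ol | OC/C=C(\C)CCc1ccco1 | intermediate
5 | {(2S,3S)-3-[2-(furan-2-yl)ethyl]-3-methyloxiran-2-yl}methanol | OC[C@@H]1O[C@@]1(C)CCc1ccco1 | intermediate
6 | (3S)-5-(furan-2-yl)-3-methylpentane-1,3-diol | OCC[C@](O)(C)CCc1ccco1 | intermediate
7 | (3S)-5-(furan-2-yl)-3-methyl-1-{[tri(propan-2-yl)silyl]oxy}pentan-3-ol | CC(C)[Si](OCC[C@](O)(C)CCc1ccco1)(C(C)C)C(C)C | intermediate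
8 | trichloroethylene | ClC=C(Cl)Cl | starting material
9 | {[(3S)-3-{[(E)-1,2-dichloroethenyl]oxy}-5-(furan-2-yl)-3-methylpentyl]oxy}tri(propan-2-yl)silane | CC(C)[Si](OCC[C@](O/C(Cl)=C\Cl)(C)CCc1ccco1)(C(C)C)C(C)C | intermediate (not isolated)
10 | {[(3S)-3-(ethynyloxy)-5-(furan-2-yl)-3-methylpentyl]oxy}tri(propan-2-yl)silane | CC(C)[Si](OCC[C@](OC#C)(C)CCc1ccco1)(C(C)C)C(C)C | intermediate (precursor of the key step)
11 | (2S)-2-methyl-2-(2-{[tri(propan-2-yl)silyl]oxy}ethyl)-3,4-dihydro-2H-pyrano[2,3-c]oxepine (oxepine tautomer) | CC(C)[Si](OCC[C@]1(C)CCC2=CC=COC=C2O1)(C(C)C)C(C)C | intermediate (not isolated)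
12 | (2S)-2-methyl-2-(2-{[tri(propan-2-yl)silyl]oxy}ethyl)-3,4,7,8-tetrahydro-2H-chromene 7,8-oxide (arene oxide, both oxirane diastereomers) | CC(C)[Si](OCC[C@]1(C)CCC2=C(O1)C3OC3C=C2)(C(C)C)C(C)C | intermediate (not isolated)
13 | (2S)-2-methyl-2-(2-{[tri(propan-2-yl)silyl]oxy}ethyl)-3,4-dihydro-2H-chromen-8-ol | CC(C)[Si](OCC[C@]1(C)CCc2cccc(O)c2O1)(C(C)C)C(C)C | intermediate (product of the key step)
14 | (2S)-5-iodo-2-methyl-2-(2-{[tri(propan-2-yl)silyl]oxy}ethyl)-3,4-dihydro-2H-chromen-8-ol | CC(C)[Si](OCC[C@]1(C)CCc2c(I)ccc(O)c2O1)(C(C)C)C(C)C | intermediate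
15 | {[(2S)-5-iodo-2-methyl-2-(2-{[tri(propan-2-yl)silyl]oxy}ethyl)-3,4-dihydro-2H-chromen-8-yl]oxy}tri(propan-2-yl)silane | CC(C)[Si](OCC[C@]1(C)CCc2c(I)ccc(O[Si](C(C)C)(C(C)C)C(C)C)c2O1)(C(C)C)C(C)C | intermediate
16 | {[(2R)-4-bromo-5-iodo-2-methyl-2-(2-{[tri(propan-2-yl)silyl]oxy}ethyl)-3,4-dihydro-2H-chromen-8-yl]oxy}tri(propan-2-yl)silane (both C4 epimers) | CC(C)[Si](OCC[C@]1(C)CC(Br)c2c(I)ccc(O[Si](C(C)C)(C(C)C)C(C)C)c2O1)(C(C)C)C(C)C | intermediate (not isolated)
17 | {[(2R)-5-iodo-2-methyl-2-(2-{[tri(propan-2-yl)silyl]oxy}ethyl)-2H-chromen-8-yl]oxy}tri(propan-2-yl)silane | CC(C)[Si](OCC[C@]1(C)C=Cc2c(I)ccc(O[Si](C(C)C)(C(C)C)C(C)C)c2O1)(C(C)C)C(C)C | intermediate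
18 | 2-[(2R)-5-iodo-2-methyl-8-{[tri(propan-2-yl)silyl]oxy}-2H-chromen-2-yl]ethan-1-ol | OCC[C@]1(C)C=Cc2c(I)ccc(O[Si](C(C)C)(C(C)C)C(C)C)c2O1 | intermediate
19 | [(2R)-5-iodo-2-methyl-8-{[tri(propan-2-yl)silyl]oxy}-2H-chromen-2-yl]acetaldehyde | O=CC[C@]1(C)C=Cc2c(I)ccc(O[Si](C(C)C)(C(C)C)C(C)C)c2O1 | intermediate
20 | 1-(triphenyl-λ5-phosphanylidene)propan-2-one | CC(=O)C=P(c1ccccc1)(c1ccccc1)c1ccccc1 | starting material
21 | (3E)-5-[(2R)-5-iodo-2-methyl-8-{[tri(propan-2-yl)silyl]oxy}-2H-chromen-2-yl]pent-3-en-2-one | CC(=O)/C=C/C[C@]1(C)C=Cc2c(I)ccc(O[Si](C(C)C)(C(C)C)C(C)C)c2O1 | intermediate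
22 | (3E)-5-[(2R)-5-iodo-2-methyl-8-{[tri(propan-2-yl)silyl]oxy}-2H-chromen-2-yl]-2-methylpent-3-en-2-ol | CC(C)(O)/C=C/C[C@]1(C)C=Cc2c(I)ccc(O[Si](C(C)C)(C(C)C)C(C)C)c2O1 | intermediate
23 | 2,4-dihydroxybenzaldehyde | O=Cc1ccc(O)cc1O | starting material
24 | 2,4-bis{[tri(propan-2-yl)silyl]oxy}benzaldehyde | O=Cc1ccc(O[Si](C(C)C)(C(C)C)C(C)C)cc1O[Si](C(C)C)(C(C)C)C(C)C | intermediate
25 | 1-(2,4-bis{[tri(propan-2-yl)silyl]oxy}phenyl)prop-2-en-1-ol (racemic) | C=CC(O)c1ccc(O[Si](C(C)C)(C(C)C)C(C)C)cc1O[Si](C(C)C)(C(C)C)C(C)C | intermediate
26 | 1-(2,4-bis{[tri(propan-2-yl)silyl]oxy}phenyl)-3-[(2R)-2-[(2E)-4-hydroxy-4-methylpent-2-en-1-yl]-2-methyl-8-{[tri(propan-2-yl)silyl]oxy}-2H-chromen-5-yl]propan-1-one | CC(C)(O)/C=C/C[C@]1(C)C=Cc2c(CCC(=O)c3ccc(O[Si](C(C)C)(C(C)C)C(C)C)cc3O[Si](C(C)C)(C(C)C)C(C)C)ccc(O[Si](C(C)C)(C(C)C)C(C)C)c2O1 | intermediate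
27 | 1-(2,4-dihydroxyphenyl)-3-{(2R)-8-hydroxy-2-[(2E)-4-hydroxy-4-methylpent-2-en-1-yl]-2-methyl-2H-chromen-5-yl}propan-1-one | CC(C)(O)/C=C/C[C@]1(C)C=Cc2c(CCC(=O)c3ccc(O)cc3O)ccc(O)c2O1 | target

## Step count and risk

Total: 18 steps. Longest linear sequence: 16 steps (steps 1–14, 17 and 18); the side branch to 25 (steps 15 and 16) has 2 steps.

Least certain steps:

**Step 7 (key step).** The most likely failure is heterolysis of the tertiary C–O bond of the gold-activated ynol ether, or its retro-ene loss of ketene, running faster than attack by the furan, because the carbinol carbon is fully substituted and the usual substrates are not. Intermolecular attack by the free C5 position of a second furan, or addition of the product phenol to unreacted ynol ether, are the next risks.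

Fallback: give up the furan and buy ring A, setting out from 2 and returning at 13. Olefination of 2 with 4-(2-bromophenyl)butan-2-one F1 should give ethyl (2E)-5-(2-bromophenyl)-3-methylpent-2-enoate F2. The reagents of steps 2–5 would then lead through (2E)-5-(2-bromophenyl)-3-methylpent-2-en-1-ol F3, {(2S,3S)-3-[2-(2-bromophenyl)ethyl]-3-methyloxiran-2-yl}methanol F4 and (3S)-5-(2-bromophenyl)-3-methylpentane-1,3-diol F5 to (3S)-5-(2-bromophenyl)-3-methyl-1-{[tri(propan-2-yl)silyl]oxy}pentan-3-ol F6. An intramolecular C–O coupling of the tertiary alcohol with the aryl bromide (Pd(OAc)2, a di-tert-butyl(biaryl)phosphine, Cs2CO3, toluene) would close ring B to {2-[(2S)-2-methyl-3,4-dihydro-2H-chromen-2-yl]ethoxy}tri(propan-2-yl)silane F7. Lithiation ortho to O1 (s-BuLi, TMEDA), borylation with B(OMe)3 and oxidation with H2O2 would place the hydroxyl on C8 and give 13.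

**Step 6.** The hindered tertiary alkoxide may add too slowly to dichloroacetylene, and the tertiary ethynyl ether may lose ketene thermally during work-up.

Fallback, from 7 back to 10, without an alkoxide: formylation of 7 (acetic formic anhydride, pyridine) to (3S)-1-(furan-2-yl)-3-methyl-5-{[tri(propan-2-yl)silyl]oxy}pentan-3-yl formate F8; dibromo-olefination of the formate (CBr4, PPh3) to {[(3S)-3-[(2,2-dibromoethenyl)oxy]-5-(furan-2-yl)-3-methylpentyl]oxy}tri(propan-2-yl)silane F9; then n-BuLi at −78 °C and a protic quench to give 10.

**Step 10.** Ionic bromination of the electron-rich ring, addition of bromine to the chromene as it forms, or HBr-induced loss of a silyl group may compete with the radical substitution at C4.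

Fallback, from 15 directly to 17: dehydrogenation by hydride abstraction with 2,3-dichloro-5,6-dicyano-1,4-benzoquinone in 1,4-dioxane at 80 °C, the classical chroman-to-chromene method. It makes no new compound.

**Step 11.** The primary triisopropylsilyl ether is slow to cleave with acid, so partial loss of the aryl silyl ether or acid-catalysed addition of methanol across C3=C4 may set in before conversion is complete.

Fallback, from 17 back to 18: remove both silyl groups with n-Bu4NF to give (2R)-2-(2-hydroxyethyl)-5-iodo-2-methyl-2H-chromen-8-ol F10, then deprotonate only the phenol with one equivalent of NaH and silylate the phenoxide with i-Pr3SiCl.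

**Step 17.** β-Hydride elimination may go toward the new benzylic CH2 (giving the arylated allylic alcohol), or 25 may be isomerised or ionised by palladium before it couples, since it is a very electron-rich benzylic and allylic alcohol.

Fallback, from 25 and 22 back to 26: oxidise 25 with MnO2 to 1-(2,4-bis{[tri(propan-2-yl)silyl]oxy}phenyl)prop-2-en-1-one F11. Couple F11 with 22 in an ordinary Heck reaction (Pd(OAc)2, n-Bu4NCl, NaHCO3, DMF) to the chalcone (2E)-1-(2,4-bis{[tri(propan-2-yl)silyl]oxy}phenyl)-3-[(2R)-2-[(2E)-4-hydroxy-4-methylpent-2-en-1-yl]-2-methyl-8-{[tri(propan-2-yl)silyl]oxy}-2H-chromen-5-yl]prop-2-en-1-one F12. Reduce the enone selectively with [(Ph3P)CuH]6, which leaves the ring alkene and the side-chain alkene alone, to give 26.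

## Further compounds

F1 | step 7 | 4-(2-bromophenyl)butan-2-one | CC(=O)CCc1ccccc1Br
F2 | step 7 | ethyl (2E)-5-(2-bromophenyl)-3-methylpent-2-enoate | CCOC(=O)/C=C(\C)CCc1ccccc1Br
F3 | step 7 | (2E)-5-(2-bromophenyl)-3-methylpent-2-en-1-ol | OC/C=C(\C)CCc1ccccc1Br
F4 | step 7 | {(2S,3S)-3-[2-(2-bromophenyl)ethyl]-3-methyloxiran-2-yl}methanol | OC[C@@H]1O[C@@]1(C)CCc1ccccc1Br
F5 | step 7 | (3S)-5-(2-bromophenyl)-3-methylpentane-1,3-diol | OCC[C@](O)(C)CCc1ccccc1Br
F6 | step 7 | (3S)-5-(2-bromophenyl)-3-methyl-1-{[tri(propan-2-yl)silyl]oxy}pentan-3-ol | CC(C)[Si](OCC[C@](O)(C)CCc1ccccc1Br)(C(C)C)C(C)C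
F7 | step 7 | {2-[(2S)-2-methyl-3,4-dihydro-2H-chromen-2-yl]ethoxy}tri(propan-2-yl)silane | CC(C)[Si](OCC[C@]1(C)CCc2ccccc2O1)(C(C)C)C(C)C
F8 | step 6 | (3S)-1-(furan-2-yl)-3-methyl-5-{[tri(propan-2-yl)silyl]oxy}pentan-3-yl formate | CC(C)[Si](OCC[C@](OC=O)(C)CCc1ccco1)(C(C)C)C(C)C
F9 | step 6 | {[(3S)-3-[(2,2-dibromoethenyl)oxy]-5-(furan-2-yl)-3-methylpentyl]oxy}tri(propan-2-yl)silane | CC(C)[Si](OCC[C@](OC=C(Br)Br)(C)CCc1ccco1)(C(C)C)C(C)C
F0 | step 10 | none | none
F10 | step 11 | (2R)-2-(2-hydroxyethyl)-5-iodo-2-methyl-2H-chromen-8-ol | OCC[C@]1(C)C=Cc2c(I)ccc(O)c2O1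
F11 | step 17 | 1-(2,4-bis{[tri(propan-2-yl)silyl]oxy}phenyl)prop-2-en-1-one | C=CC(=O)c1ccc(O[Si](C(C)C)(C(C)C)C(C)C)cc1O[Si](C(C)C)(C(C)C)C(C)C
F12 | step 17 | (2E)-1-(2,4-bis{[tri(propan-2-yl)silyl]oxy}phenyl)-3-[(2R)-2-[(2E)-4-hydroxy-4-methylpent-2-en-1-yl]-2-methyl-8-{[tri(propan-2-yl)silyl]oxy}-2H-chromen-5-yl]prop-2-en-1-one | CC(C)(O)/C=C/C[C@]1(C)C=Cc2c(/C=C/C(=O)c3ccc(O[Si](C(C)C)(C(C)C)C(C)C)cc3O[Si](C(C)C)(C(C)C)C(C)C)ccc(O[Si](C(C)C)(C(C)C)C(C)C)c2O1
A1 | alternative 1 | 3-bromo-2-[(1Z,3R)-3-hydroxy-3-methylhexa-1,5-dien-1-yl]-4-(methoxymethoxy)benzaldehyde | C=CC[C@](O)(C)/C=C\c1c(C=O)ccc(OCOC)c1Br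
A2 | alternative 1 | (2R)-2-allyl-8-(methoxymethoxy)-2-methyl-2H-chromene-5-carbaldehyde | C=CC[C@]1(C)C=Cc2c(C=O)ccc(OCOC)c2O1
A3 | alternative 2 | tert-butyl{[(3R)-3-[5-bromo-2-(methoxymethoxy)phenoxy]-3-methylpent-4-yn-1-yl]oxy}dimethylsilane | CC(C)(C)[Si](C)(C)OCC[C@](Oc1cc(Br)ccc1OCOC)(C)C#C
A4 | alternative 2 | tert-butyl{2-[(2R)-5-bromo-8-(methoxymethoxy)-2-methyl-2H-chromen-2-yl]ethoxy}dimethylsilane | CC(C)(C)[Si](C)(C)OCC[C@]1(C)C=Cc2c(Br)ccc(OCOC)c2O1
A5 | alternative 3 | (2R)-4-bromo-7-(methoxymethoxy)-2-methyl-2-(prop-2-en-1-yl)-1-benzofuran-3(2H)-one | C=CC[C@]1(C)C(=O)c2c(Br)ccc(OCOC)c2O1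
A6 | alternative 3 | (2R)-5-bromo-8-(methoxymethoxy)-2-methyl-2-(prop-2-en-1-yl)-2H-chromen-3(4H)-one | C=CC[C@]1(C)C(=O)Cc2c(Br)ccc(OCOC)c2O1
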